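# Proposed total synthesis of CID124202369 (compound 14)

## Analysis of the target

1. Compound 14 is a 24-membered meta,para-cyclophane with no stereocentre. Its only stereochemical elements are two E double bonds, C7=C8 and C7'=C8', which are remote from each other and must be set independently.
2. Ring A is a 1,3,4-trisubstituted benzene: C1 carries the chain C7=C8–C9(=O), C3 the ether oxygen and C4 the O-sulfate. Ring B is 1',4'-disubstituted: C1' carries C7'=C8'–C9'(=O) and C4' the ether oxygen. The C3–O–C4' diaryl ether joins the two rings on one side.
3. Spermidine, N1–(CH2)3–N4–(CH2)4–N8, completes the ring on the other side. C9' sits on N1 (propyl end), C9 on N8 (butyl end), and N4 is a free secondary amine.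
4. Three groups are sensitive. The aryl sulfate monoester is lost in acid or by solvolysis, is ionic, and forms an inner salt with N4. The N4–H would be sulfamated and would add to acrylamides. The cinnamamide double bonds rule out hydrogenolysis and can drift from E to Z in light.
5. No single bond is hard. The difficulty is three selections at once: ring against oligomer, O- against N-sulfation, and the head-to-tail orientation of an unsymmetrical triamine on an unsymmetrical diaryl ether, where the wrong isomer differs only in the place of one CH2 group.
6. The feature that invites the strategy is that the two look-alike cinnamamides sit on electronically different carbons. C1 of ring A is para to the C4 oxygen, the most nucleophilic C–H position of a 2-aryloxyphenol, so it can be iodinated late. C1' of ring B is para to the ether oxygen, where a formyl group is exactly the activator that lets the C4'–O bond be made by SNAr.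
7. A second feature is the 1,3-relation of N1 and N4. Of the nitrogen pairs, only this one can be bridged by a single carbon atom into a six-membered aminal.
8. There is a hidden trap. A free C4 phenoxide next to a C3–O–aryl group whose aryl ring is formyl-activated can pass ring B from O3 to O4 by a Smiles migration, so the timing of the sulfation matters.

## Retrosynthetic reasoning

**Disconnection 1, 14 to 13 (one carbon placed between N1 and N4).** Going backwards, a methylene group is inserted between the amide nitrogen N1 and the amine nitrogen N4, which gives hexahydropyrimidine 13. This is preferred to a carbamate or sulfonamide on N4 because the one carbon does three jobs: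
- It distinguishes N1 from N8 at the very start.
- It makes N4 tertiary, so N4 can neither be acylated or sulfamated nor add to an acrylamide.
- As an N-acyl aminal it opens reversibly near neutral pH, so it can leave without the acid that would cost the sulfate.

The forward reaction must remove this carbon irreversibly with a carbon nucleophile that leaves the cinnamamides alone.

**Disconnection 2, 13 to 11 and 6 by way of 12 (key step; C7'=C8' and C1–C7).** The two cinnamamides are cut at different bonds: ring A at its aryl–vinyl bond C1–C7 and ring B at its double bond C7'=C8'.
- This splits the macrocycle into a 9-atom piece, iodo aldehyde 11, and a 15-atom piece, 6, which carries an acrylamide on N8 and a phosphonoacetamide on N1.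
- Two cuts of the same kind would leave two equal pairs of partners and no control of orientation. Two cuts of different kinds give orthogonal pairs (iodide with acrylamide, aldehyde with phosphonate), so the constitution of the product is written into the fragments.
- The opposite assignment (formyl at C1, halogen at C1') is rejected. Ring B would lose its SNAr activator and the symmetric starting material 7 could no longer be used.
- The forward reaction has to form both C–C connections, set both E geometries and close the 24-membered ring in one flask. It does so by a Heck reaction at normal concentration followed by an intramolecular Horner–Wadsworth–Emmons olefination under dilution.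

**Disconnection 3, 11 to 10 (S–O bond).** The sulfate is installed before the key step, not after it. In 10 the Smiles migration described above is no longer degenerate, so 10 must not meet a base able to form its phenoxide. Once sulfated, the C4 oxygen is not nucleophilic, and the sulfate monoanion tolerates amine bases and palladium catalysis. The functional group of the target therefore serves as its own protecting group, and no nitrogen is present at this stage to compete.

**Disconnection 4, 10 to 9 (C1–I) and 9 to 7 and 8 (C4'–O).** The iodine is removed to give the bare diaryl ether 9. The forward iodination relies on the intrinsic preference for the position para to the free OH. The ether bond is cut at C4'–O because the formyl group of 8 activates this carbon for SNAr. Because 7 is symmetric, neither O3/O4 selectivity nor a protecting group is needed.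

**Disconnection 5, 6 to 2, 3 and 4 by way of 5 (N8–C9 and N1–C9'), and 2 to 1.** Both amide bonds of the target are made early and intermolecularly, where they are easiest. In 2 the primary N8 amine and the secondary ring N1–H differ enough for sequential acylation in one flask, first with 3 and then with 4. Removing the aminal carbon from 2 leads back to spermidine 1.

## Alternatives that were turned down

**Alternative 1:** (textbook) Disconnection of the amide bond N8–C9. The forward key step is a high-dilution macrolactamisation of seco amino acid A1 (N4-Boc, C4-O-benzyl) with a coupling agent, giving protected macrolactam A2.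
- The ring closure makes only one C–N bond, the easiest bond of the target.
- A1 needs two orthogonally masked acrylic acid termini, two kinds of nitrogen protection on 1 and a phenol protecting group, which puts the route well above ten steps.
- The end game is also awkward. The benzyl group cannot be removed by hydrogenolysis without saturating C7=C8 and C7'=C8'. The Boc group needs acid, so it must go before sulfation, which would then meet a free N4–H.

**Alternative 2:** Disconnection of the ether bond C3–O in the biomimetic sense. The forward key step is anodic one-electron oxidation of the bis(4-hydroxycinnamoyl) aminal A3 and O–C coupling of the phenoxyl radical, giving macrocyclic phenol A4.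
- It is very short, but nothing in A3 secures the selectivity it needs.
- The spin density of a 4-hydroxycinnamoyl radical is highest at C8 and at oxygen, so C8–C8', C8–C5' and C8–O couplings should outrun O–C3 coupling.
- The two rings are the same chromophore, so either can act as the oxygen donor, and A4 and its orientation isomer A5 are equally likely.
- The tertiary N4 amine is oxidised in the same potential range.
- A4 is more electron-rich than A3 and would be oxidised further.

**Alternative 3:** Disconnection of both aryl–vinyl bonds, C1–C7 and C1'–C7'. The forward key step is a double Heck macrocyclisation of diiodide A6 with bis-acrylamide A7.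
- It makes as many bonds as the chosen key step, but from two pairs of the same kind.
- Neither iodide can recognise its acrylamide, so A4 and A5 would form as a statistical mixture of isomers that differ only in the place of one CH2 group and would be very hard to separate.
- A6 itself is awkward to make, because the second iodination (ring B) has to compete with the free ortho position of the phenol ring.

Key step: step 6

Remark on the chemistry: sulfate monoesters are drawn in the neutral O–SO3H form used in the target SMILES; 11 and 12 are expected to be handled as triethylammonium salts, 13 and 14 as inner salts with N4.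

## Route

Step 1
Reactants: 1 spermidine
Product: 2 4-(1,3-diazinan-1-yl)butan-1-amine (the N1,N4-methylene aminal of spermidine)
Conditions: 37% aq. CH2O (1.0 equiv), H2O, 0 °C to rt
Reagents that add atoms: formaldehyde, C=O
Why: Cyclocondensation to an aminal under thermodynamic control: only the 1,3-related pair N1/N4 can close a six-membered ring over one carbon, whereas N4/N8 would need a seven-membered ring, so N8 remains the only primary amine. No stereocentre is formed.

Step 2
Reactants: 2 4-(1,3-diazinan-1-yl)butan-1-amine; 3 N-succinimidyl acrylate; 4 diethylphosphonoacetic acid
Product: 6 diethyl (2-oxo-2-{3-[4-(prop-2-enoylamino)butyl]-1,3-diazinan-1-yl}ethyl)phosphonate, via N8-acryloyl aminal 5 (not isolated)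
Conditions: 3 (1.0 equiv, slow addition), iPr2NEt, CH2Cl2, −40 to 0 °C; then 4, DIC, HOBt (cat.), 0 °C to rt
Reagents that add atoms: none
Why: Chemoselective N-acylation with an active ester, then carbodiimide coupling in the same flask: the unhindered primary N8 amine reacts faster than the secondary ring N1–H, whose nucleophilicity is lowered by the geminal nitrogen, and the low temperature favours acyl transfer over conjugate addition. Capping N1 at once removes the last N–H amine that could add to the acrylamide of 5.

Step 3
Reactants: 7 catechol; 8 4-fluorobenzaldehyde
Product: 9 4-(2-hydroxyphenoxy)benzaldehyde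
Conditions: 7 (3 equiv), K2CO3, DMF, 100 °C, Ar
Reagents that add atoms: none
Why: SNAr by addition–elimination through a Meisenheimer adduct stabilised by the para formyl group. Catechol is symmetric, so there is no regiochemical question and the O-to-O Smiles migration of the product phenoxide is degenerate; the excess of 7 holds back a second arylation.

Step 4
Reactants: 9 4-(2-hydroxyphenoxy)benzaldehyde
Product: 10 4-(2-hydroxy-5-iodophenoxy)benzaldehyde
Conditions: NIS (1.0 equiv), TsOH·H2O (10 mol %), MeCN, 0 °C to rt, dark
Reagents that add atoms: N-iodosuccinimide, O=C1CCC(=O)N1I
Why: Electrophilic aromatic iodination governed by intrinsic preference: the free OH is by far the strongest donor and the aryloxy oxygen is drained by the formyl-bearing ring B, so attack should go para to OH (the future C1), with the more crowded ortho position as the only rival. The acidic medium excludes the phenoxide and with it the Smiles migration, and the aldehyde is inert to NIS.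

Step 5
Reactants: 10 4-(2-hydroxy-5-iodophenoxy)benzaldehyde
Product: 11 2-(4-formylphenoxy)-4-iodophenyl hydrogen sulfate (handled as triethylammonium salt)
Conditions: SO3·pyridine (2 equiv), pyridine, rt; then Et3N, evaporation; SiO2 (CH2Cl2–MeOH–Et3N)
Reagents that add atoms: sulfur trioxide pyridine complex, [O-]S(=O)(=O)[n+]1ccccc1
Why: O-sulfation of a phenol with a sulfur trioxide amine complex; pyridine is too weak a base to form the phenoxide, so the migration of ring B from O3 to O4 cannot start, and after sulfation the C4 oxygen is no longer nucleophilic. The aldehyde and the C–I bond are inert to the reagent, and no nitrogen nucleophile is present at this stage.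

Step 6
Reactants: 11 2-(4-formylphenoxy)-4-iodophenyl hydrogen sulfate; 6 diethyl (2-oxo-2-{3-[4-(prop-2-enoylamino)butyl]-1,3-diazinan-1-yl}ethyl)phosphonate
Product: 13 macrocyclic (7E,7'E)-bis-cinnamamide C4 hydrogen sulfate bearing the N1-CH2-N4 aminal bridge, via linear Heck product 12 (not isolated)
Conditions: Pd(OAc)2 (5 mol %), P(o-tol)3 (12 mol %), Et3N (3 equiv), MeCN, 80 °C, 0.1 M; then syringe-pump addition of this solution to LiCl (15 equiv), DBU (15 equiv), MeCN, 40 °C, final 1 mM; C18 chromatography
Reagents that add atoms: none
Why: Stage one is a Mizoroki–Heck reaction: zerovalent palladium, formed in the flask from Pd(OAc)2 and P(o-tol)3, inserts into the C1–I bond of 11, the aryl group is delivered syn to the unsubstituted terminus of the N8 acrylamide of 6, and syn β-hydride elimination after bond rotation gives the E C7=C8 bond of 12. Et3N cannot deprotonate the phosphonoacetamide, so aldehyde and phosphonate should pass this concentrated stage untouched. Stage two is an intramolecular Horner–Wadsworth–Emmons olefination under Masamune–Roush conditions: Li+ chelated between the P=O and C9'=O oxygens acidifies C8'–H for DBU, addition to the ring B aldehyde is reversible, and collapse of the less crowded trans-oxaphosphetane gives the E C7'=C8' bond. The closest known reaction types are one-pot Heck/olefination sequences to distyrylarenes and HWE macrocyclisations of phosphonoacetates and phosphonoacetamides to large-ring enoates and enamides. One ring is closed, the 24-membered macrocycle (22-membered along the short path over the aminal carbon), end to end by C=C formation under pseudo-high dilution; at this size no ring strain opposes the E preference of either reaction, and no stereocentre is formed. The orientation (C9 on N8, C9' on N1) is secured by orthogonal pairing, since the iodide can only react with the acrylamide and the aldehyde only with the phosphonate. Ring closure is favoured over oligomerisation by the slow addition and by the few free rotors of 12: the planar cinnamamide, the bent diaryl ether and the chair hexahydropyrimidine leave little more than the butyl chain flexible. The sulfate monoanion is inert to palladium, Et3N and DBU and keeps the C4 oxygen from attacking the formyl-activated ring B.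

Step 7
Reactants: 13 macrocyclic (7E,7'E)-bis-cinnamamide C4 hydrogen sulfate bearing the N1-CH2-N4 aminal bridge
Product: 14 target macrocycle CID124202369 (inner salt)
Conditions: dimedone (3 equiv), pyridine (2 equiv), EtOH–H2O, 50 °C, dim light; C18 chromatography
Reagents that add atoms: none
Why: Knoevenagel-type methylene transfer, the known way to unmask polyamine hexahydropyrimidines with an active methylene compound: the N-acyl aminal opens reversibly to the N4 iminium ion and the N1–H amide, the enol of dimedone takes up the carbon, and a second dimedone adds to the methylene intermediate, so the carbon ends in an inert bis-adduct and no Michael acceptor is left beside the freed N4–H. The medium is only weakly acidic and buffered, which the aryl sulfate and both E cinnamamides should tolerate.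

## Compound list

1 | spermidine, N-(3-aminopropyl)butane-1,4-diamine | NCCCCNCCCN | starting material
2 | 4-(1,3-diazinan-1-yl)butan-1-amine | NCCCCN1CCCNC1 | intermediate
3 | N-succinimidyl acrylate | C=CC(=O)ON1C(=O)CCC1=O | starting material
4 | diethylphosphonoacetic acid | CCOP(=O)(CC(=O)O)OCC | starting material
5 | N-[4-(1,3-diazinan-1-yl)butyl]prop-2-enamide (formed and used in the flask) | C=CC(=O)NCCCCN1CCCNC1 | intermediate
6 | diethyl (2-oxo-2-{3-[4-(prop-2-enoylamino)butyl]-1,3-diazinan-1-yl}ethyl)phosphonate | C=CC(=O)NCCCCN1CCCN(C1)C(=O)CP(=O)(OCC)OCC | intermediate
7 | catechol | Oc1ccccc1O | starting material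
8 | 4-fluorobenzaldehyde | O=Cc1ccc(F)cc1 | starting material
9 | 4-(2-hydroxyphenoxy)benzaldehyde | O=Cc1ccc(Oc2ccccc2O)cc1 | intermediate
10 | 4-(2-hydroxy-5-iodophenoxy)benzaldehyde | O=Cc1ccc(Oc2cc(I)ccc2O)cc1 | intermediate
11 | 2-(4-formylphenoxy)-4-iodophenyl hydrogen sulfate | O=Cc1ccc(Oc2cc(I)ccc2OS(=O)(=O)O)cc1 | intermediate
12 | (E)-N-{4-[3-(diethoxyphosphorylacetyl)-1,3-diazinan-1-yl]butyl}-3-[3-(4-formylphenoxy)-4-(sulfooxy)phenyl]prop-2-enamide (formed and used in the flask) | O=Cc1ccc(Oc2cc(/C=C/C(=O)NCCCCN3CCCN(C3)C(=O)CP(=O)(OCC)OCC)ccc2OS(=O)(=O)O)cc1 | intermediate
13 | macrocyclic (7E,7'E)-bis-cinnamamide, C4 hydrogen sulfate, N1 and N4 bridged by CH2 | O=C1/C=C/c2ccc(OS(=O)(=O)O)c(c2)Oc2ccc(cc2)/C=C/C(=O)N2CCCN(C2)CCCCN1 | intermediate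
14 | CID124202369, (7E,7'E)-macrocycle with C4 hydrogen sulfate and free N4–H | O=C1/C=C/c2ccc(OS(=O)(=O)O)c(c2)Oc2ccc(cc2)/C=C/C(=O)NCCCNCCCCN1 | target

## Step count and risk

Total step count: 7 steps.

Longest linear sequence: 5 steps (steps 3, 4, 5, 6 and 7, from 7 and 8). The second branch (steps 1 and 2, from 1) joins at step 6.

**Step 6 (key step).**
- What may go wrong: intermolecular olefination may overtake ring closure. A tertiary phosphonoacetamide is only partly deprotonated by DBU and LiCl, so 12 may accumulate during the addition. Olefination could also begin already in the concentrated Heck stage.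
- Fallback: this closes the ring at the other cut. It sets out from 11 and 6. A Masamune–Roush olefination at ordinary concentration (LiCl, DBU, MeCN, rt) joins aldehyde and phosphonate first and gives the linear iodo acrylamide sulfate F1, which is isolated. The macrocycle is then closed at C1–C7 by a Heck macrocyclisation under Jeffery conditions (Pd(OAc)2, Bu4NCl, NaHCO3, DMF, 80 °C, slow addition). This comes back to the route at 13.

**Step 2.**
- What may go wrong: chemoselectivity between N8 and N1 may be lost in the first acylation, and an amine may add in conjugate fashion to the activated acrylate. Both nitrogen atoms are nucleophilic, and the liberated acid partly protonates the more basic primary amine.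
- Fallback: the acrylamide is installed last. The fallback sets out from 2. Ethyl trifluoroacetate, which acylates only primary amines, gives the N8-trifluoroacetamide F2. Coupling of 4 with DIC at N1 gives the phosphonoacetamide F3. K2CO3 in MeOH–H2O frees the primary amine F4. Acylation of F4 with 3, now without any competing N–H amine, comes back to the route at 6.

**Step 7.**
- What may go wrong: the sulfate may be lost by solvolysis in the warm, weakly acidic medium, or the N-acyl aminal may open too slowly, so that longer heating is needed and the first problem grows.
- Fallback: the loss of the sulfate is accepted and the sulfate is put back under a base-labile nitrogen protecting group. The fallback sets out from 13.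
  - Aqueous HCl in MeOH at 50 °C removes both the aminal carbon and the sulfate and gives the macrocyclic amino phenol F5.
  - Fmoc-OSu with NaHCO3 protects N4 in preference to the phenol and gives the carbamate F6.
  - SO3·pyridine in pyridine gives the N4-Fmoc sulfate F7.
  - Piperidine in DMF, to which aryl sulfates and cinnamamides are inert, comes back to the route at 14.

**Step 4.**
- What may go wrong: iodination may occur at the position ortho to OH, or twice, because the phenol ring stays activated after the first substitution.
- Fallback: the iodine is bought in place. The fallback sets out from 8. SNAr with commercial 5-iodo-2-methoxyphenol (K2CO3, DMF, 100 °C) gives the methyl ether F8. BBr3 in CH2Cl2 (−78 to 0 °C) cleaves the methyl ether without base and comes back to the route at 10.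

## Further compounds

F1 | step 6 | 2-{4-[(E)-3-oxo-3-{3-[4-(prop-2-enoylamino)butyl]-1,3-diazinan-1-yl}prop-1-enyl]phenoxy}-4-iodophenyl hydrogen sulfate | C=CC(=O)NCCCCN1CCCN(C1)C(=O)/C=C/c1ccc(Oc2cc(I)ccc2OS(=O)(=O)O)cc1
F2 | step 2 | N-[4-(1,3-diazinan-1-yl)butyl]-2,2,2-trifluoroacetamide | FC(F)(F)C(=O)NCCCCN1CCCNC1
F3 | step 2 | diethyl (2-oxo-2-{3-[4-(2,2,2-trifluoroacetamido)butyl]-1,3-diazinan-1-yl}ethyl)phosphonate | FC(F)(F)C(=O)NCCCCN1CCCN(C1)C(=O)CP(=O)(OCC)OCC
F4 | step 2 | diethyl {2-[3-(4-aminobutyl)-1,3-diazinan-1-yl]-2-oxoethyl}phosphonate | NCCCCN1CCCN(C1)C(=O)CP(=O)(OCC)OCC
F5 | step 7 | (7E,7'E)-macrocycle with free C4–OH and free N4–H | O=C1/C=C/c2ccc(O)c(c2)Oc2ccc(cc2)/C=C/C(=O)NCCCNCCCCN1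
F6 | step 7 | N4-Fmoc derivative of the macrocyclic amino phenol | O=C1/C=C/c2ccc(O)c(c2)Oc2ccc(cc2)/C=C/C(=O)NCCCN(C(=O)OCC2c3ccccc3-c3ccccc23)CCCCN1
F7 | step 7 | N4-Fmoc macrocycle C4 hydrogen sulfate | O=C1/C=C/c2ccc(OS(=O)(=O)O)c(c2)Oc2ccc(cc2)/C=C/C(=O)NCCCN(C(=O)OCC2c3ccccc3-c3ccccc23)CCCCN1
F8 | step 4 | 4-(5-iodo-2-methoxyphenoxy)benzaldehyde | COc1ccc(I)cc1Oc1ccc(C=O)cc1
A1 | alternative 1 | seco amino acid, N4-Boc, C4-O-benzyl, free N8 amine and free C9 acid | NCCCCN(C(=O)OC(C)(C)C)CCCNC(=O)/C=C/c1ccc(Oc2cc(/C=C/C(=O)O)ccc2OCc2ccccc2)cc1
A2 | alternative 1 | protected macrolactam, N4-Boc, C4-O-benzyl | O=C1/C=C/c2ccc(OCc3ccccc3)c(c2)Oc2ccc(cc2)/C=C/C(=O)NCCCN(C(=O)OC(C)(C)C)CCCCN1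
A3 | alternative 2 | N1,N8-bis[(E)-4-hydroxycinnamoyl]spermidine N1,N4-methylene aminal | O=C(/C=C/c1ccc(O)cc1)NCCCCN1CCCN(C1)C(=O)/C=C/c1ccc(O)cc1
A4 | alternative 2 | macrocyclic phenol with the aminal bridge, orientation of the target | O=C1/C=C/c2ccc(O)c(c2)Oc2ccc(cc2)/C=C/C(=O)N2CCCN(C2)CCCCN1
A5 | alternative 2 | orientation isomer of the macrocyclic phenol, ring A chain on N1 and ring B chain on N8 | O=C1/C=C/c2ccc(O)c(c2)Oc2ccc(cc2)/C=C/C(=O)NCCCCN2CCCN1C2
A6 | alternative 3 | 4-iodo-2-(4-iodophenoxy)phenol | Oc1ccc(I)cc1Oc1ccc(I)cc1
A7 | alternative 3 | N1,N8-bis(acryloyl)spermidine N1,N4-methylene aminal | C=CC(=O)NCCCCN1CCCN(C1)C(=O)C=C
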